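**Retrosynthetic overview**
- The target is reached by global hydrogenolysis of a dodeca-O-benzyl trimer that carries removable bromine atoms at C8 of the top and bottom units.
- Key disconnection: in one Lewis-acid operation, cut C4–C4a in both the top and the middle unit (two pyran rings) together with the C4(middle)–C6(bottom) bond. This gives an acyclic seco-dimer aldehyde and 8-bromo-tetra-O-benzylepicatechin.
- The seco-dimer comes from ortho-hydroxyalkylation of 3,5-bis(benzyloxy)phenol with an aryloxy aldehyde (future C4(top)–C8(middle) bond, made before any ring exists), followed by a second aryl ether chain on the same phenol.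
- Both aryl ether chains (C2 and C3 of each new unit) come from one (2S,3S)-cis-glycidate, made from 3,4-bis(benzyloxy)benzaldehyde by Z-olefination and Jacobsen epoxidation.
- Ring order: the bottom ring C is taken from (−)-epicatechin; rings C of the middle and top units are closed together in the penultimate step.

Assumption: (−)-epicatechin, 3,5-bis(benzyloxy)phenol and 3,4-bis(benzyloxy)benzaldehyde are treated as affordable catalogue materials.

**Route**

Step 1
Reactants: 1 (−)-epicatechin, (2R,3R)-2-(3,4-dihydroxyphenyl)chromane-3,5,7-triol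
Product: 2 5,7,3',4'-tetra-O-benzyl-(−)-epicatechin (3-OH free)
Conditions: BnBr (4.4 equiv), K2CO3, DMF, 0 °C → rt
Reagents that add atoms: benzyl bromide, BrCc1ccccc1
Why: Williamson etherification, in which K2CO3 ionises only the four phenols so the secondary 3-OH stays free and no stereocentre is touched.

Step 2
Reactants: 2 5,7,3',4'-tetra-O-benzyl-(−)-epicatechin
Product: 3 8-bromo-5,7,3',4'-tetra-O-benzyl-(−)-epicatechin
Conditions: NBS (1.0 equiv), CH2Cl2, −45 °C → rt
Reagents that add atoms: N-bromosuccinimide, O=C1CCC(=O)N1Br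
Why: Electrophilic aromatic bromination at C8, the most nucleophilic ring A position of the benzylated flavan, which leaves C6 as the only site for later C-alkylation and touches no stereocentre.

Step 3
Reactants: 4 3,4-bis(benzyloxy)benzaldehyde
Product: 5 ethyl (Z)-3-[3,4-bis(benzyloxy)phenyl]prop-2-enoate
Conditions: (PhO)2P(O)CH2CO2Et, NaH, THF, −78 °C → 0 °C
Reagents that add atoms: ethyl 2-(diphenoxyphosphoryl)acetate, CCOC(=O)CP(=O)(Oc1ccccc1)Oc1ccccc1
Why: Ando-type Z-selective Horner–Wadsworth–Emmons olefination, in which the diaryl phosphonate collapses quickly from the kinetic syn oxaphosphetane and gives the (Z)-cinnamate (typically at least 9:1 with aromatic aldehydes).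

Step 4
Reactants: 5 ethyl (Z)-3-[3,4-bis(benzyloxy)phenyl]prop-2-enoate
Product: 6 ethyl (2S,3S)-3-[3,4-bis(benzyloxy)phenyl]oxirane-2-carboxylate (cis-glycidate)
Conditions: aq NaOCl (pH 11.3), (S,S)-N,N'-bis(3,5-di-tert-butylsalicylidene)cyclohexane-1,2-diaminomanganese chloride (C36H52ClMnN2O2, trivalent manganese, 6 mol %), 4-phenylpyridine N-oxide (25 mol %), CH2Cl2, 4 °C
Reagents that add atoms: sodium hypochlorite, [Na+].[O-]Cl
Why: Jacobsen–Katsuki epoxidation of a cis-cinnamate (precedented for the para-methoxy analogue), where the (S,S) catalyst gives the (2S,3S)-cis-glycidate by analogy with (R,R) giving (2R,3R) from ethyl cis-cinnamate; this sets the two stereocentres that become C2 and C3 of each new flavan unit.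

Step 5
Reactants: 7 3,5-bis(benzyloxy)phenol
Product: 8 2-bromo-3,5-bis(benzyloxy)phenol
Conditions: NBS (1.0 equiv), i-Pr2NH (10 mol %), CH2Cl2, −20 °C
Reagents that add atoms: N-bromosuccinimide, O=C1CCC(=O)N1Br
Why: Amine-catalysed ortho-selective bromination of a phenol (hydrogen-bond-directed delivery from the N-bromoamine), placing bromine where it will become C8 of the top unit and stop that ring from acting as a nucleophile in step 11.

Step 6
Reactants: 8 2-bromo-3,5-bis(benzyloxy)phenol; 6 ethyl (2S,3S)-3-[3,4-bis(benzyloxy)phenyl]oxirane-2-carboxylate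
Product: 9 ethyl (2S,3R)-3-[2-bromo-3,5-bis(benzyloxy)phenoxy]-3-[3,4-bis(benzyloxy)phenyl]-2-hydroxypropanoate
Conditions: Cs2CO3 (0.2 equiv), DMF, 50 °C
Reagents that add atoms: none
Why: SN2 epoxide opening by phenoxide at the benzylic C3 (as in thiophenoxide openings of aryl glycidates and phenoxide openings of 3-aryl glycidols), with inversion at C3 and retention at C2, so the cis-epoxide gives the threo (2S,3R) aryl ether that maps onto a 2,3-cis (2R,3R) flavan; the product alkoxide regenerates phenoxide, so the base is catalytic.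

Step 7
Reactants: 9 ethyl (2S,3R)-3-[2-bromo-3,5-bis(benzyloxy)phenoxy]-3-[3,4-bis(benzyloxy)phenyl]-2-hydroxypropanoate
Product: 10 (2S,3R)-3-[2-bromo-3,5-bis(benzyloxy)phenoxy]-3-[3,4-bis(benzyloxy)phenyl]-2-hydroxypropanal (used crude)
Conditions: i-Bu2AlH (2.5 equiv), CH2Cl2/toluene, −78 °C; aq potassium sodium tartrate
Reagents that add atoms: none
Why: Partial ester reduction, in which the aluminium hemiacetal chelated by the neighbouring alkoxide survives at −78 °C and releases the α-hydroxy aldehyde on work-up without touching either stereocentre.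

Step 8
Reactants: 7 3,5-bis(benzyloxy)phenol; 10 (2S,3R)-3-[2-bromo-3,5-bis(benzyloxy)phenoxy]-3-[3,4-bis(benzyloxy)phenyl]-2-hydroxypropanal
Product: 12 2-[(2R,3R)-3-[2-bromo-3,5-bis(benzyloxy)phenoxy]-3-[3,4-bis(benzyloxy)phenyl]-1,2-dihydroxypropyl]-3,5-bis(benzyloxy)phenol (both C1 epimers of the side chain), via bromomagnesium phenoxide 11 (not isolated)
Conditions: 7 (1.5 equiv), EtMgBr (1.0 equiv per phenol), Et2O, 0 °C; then CH2Cl2, 10, rt; pH 7 buffer
Reagents that add atoms: none
Why: Casiraghi ortho-specific hydroxyalkylation, in which the magnesium phenoxide binds the aldehyde and delivers it only to the ortho carbon through a six-membered chelate (precedented with α-alkoxy aldehydes); this forms the future C4(top)–C8(middle) bond, and the new carbinol centre is formed unselectively, which does not matter because it is ionised in step 11.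

Step 9
Reactants: 12 2-[(2R,3R)-3-[2-bromo-3,5-bis(benzyloxy)phenoxy]-3-[3,4-bis(benzyloxy)phenyl]-1,2-dihydroxypropyl]-3,5-bis(benzyloxy)phenol; 6 ethyl (2S,3S)-3-[3,4-bis(benzyloxy)phenyl]oxirane-2-carboxylate
Product: 13 ethyl (2S,3R)-3-{2-[(2R,3R)-3-(2-bromo-3,5-bis(benzyloxy)phenoxy)-3-(3,4-bis(benzyloxy)phenyl)-1,2-dihydroxypropyl]-3,5-bis(benzyloxy)phenoxy}-3-[3,4-bis(benzyloxy)phenyl]-2-hydroxypropanoate
Conditions: 6 (1.3 equiv), Cs2CO3 (0.3 equiv), DMF, 50 °C
Reagents that add atoms: none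
Why: The same phenoxide SN2 opening of the cis-glycidate at benzylic C3 as in step 6 (only the phenol is ionised by carbonate), installing the O1–C2 ether and the threo C2/C3 pair of the middle unit with inversion at the benzylic carbon.

Step 10
Reactants: 13 seco-dimer ester (as named in step 9)
Product: 14 seco-dimer aldehyde, (2S,3R)-3-{2-[(2R,3R)-3-(2-bromo-3,5-bis(benzyloxy)phenoxy)-3-(3,4-bis(benzyloxy)phenyl)-1,2-dihydroxypropyl]-3,5-bis(benzyloxy)phenoxy}-3-[3,4-bis(benzyloxy)phenyl]-2-hydroxypropanal (used crude)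
Conditions: i-Bu2AlH (5 equiv), CH2Cl2, −78 °C; aq potassium sodium tartrate
Reagents that add atoms: none
Why: Chelation-stabilised partial reduction of the α-hydroxy ester as in step 7, with the three free hydroxyls simply consuming extra hydride and no stereocentre affected.

Step 11
Reactants: 14 seco-dimer aldehyde; 3 8-bromo-5,7,3',4'-tetra-O-benzyl-(−)-epicatechin
Product: 16 8-bromo-5,7,3',4'-tetra-O-benzylepicatechin-(4β→8)-5,7,3',4'-tetra-O-benzylepicatechin-(4β→6)-8-bromo-5,7,3',4'-tetra-O-benzylepicatechin, via doubly cyclised flavan-4-ol 15 (not isolated)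
Conditions: 3 (4 equiv, excess recovered), Yb(OTf)3 (20 mol %), CH2Cl2, 0 °C → rt, slow addition of 14
Reagents that add atoms: none
Why: Proposed new method: a Lewis-acid cascade that closes both pyran rings and makes the interflavan bond in one operation – the aldehyde is attacked by the ortho carbon of its own aryl ether (six-ring Friedel–Crafts hydroxyalkylation, ring C of the middle unit) and the resulting 4-ol ionises to the flavan-4-yl cation, while the top carbinol ionises to a cation stabilised by the middle ring A and is closed on by the free ortho carbon of the bromoaryl ether (ring C of the top unit); C4 of the top unit is set 3,4-trans (4β) because the aryl group must sit pseudo-axial, anti to the axial 3-OH, to avoid peri strain with the 5-benzyloxy group, and C4 of the middle unit is set 4β when C6 of 3 adds anti to the axial 3-OH; the closest known reactions are intramolecular Friedel–Crafts hydroxyalkylation/alkylation routes to chromans and Yb(OTf)3- or TMSOTf-mediated couplings of C4-activated tetra-O-benzylepicatechins with 8-bromo flavan nucleophiles.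

Step 12
Reactants: 16 protected trimer (as named in step 11)
Product: 17 (−)-epicatechin-(4β→8)-(−)-epicatechin-(4β→6)-(−)-epicatechin (top 2R,3R,4R; middle 2R,3R,4S; bottom 2R,3R), CNP0178679.3
Conditions: H2 (1 atm), Pd(OH)2/C, Et3N, THF/MeOH/H2O, rt
Reagents that add atoms: none
Why: Hydrogenolysis removes the twelve benzyl ethers and both aryl bromides in one step, with Et3N trapping HBr so the acid-labile interflavan bonds and all stereocentres are preserved.

**Compound list**

1 | (−)-epicatechin | Oc1cc(O)c2c(c1)O[C@H](c1ccc(O)c(O)c1)[C@H](O)C2 | starting material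
2 | 5,7,3',4'-tetra-O-benzyl-(−)-epicatechin | O(Cc3ccccc3)c1cc(OCc3ccccc3)c2c(c1)O[C@H](c4ccc(OCc5ccccc5)c(OCc5ccccc5)c4)[C@H](O)C2 | intermediate
3 | 8-bromo-5,7,3',4'-tetra-O-benzyl-(−)-epicatechin | O(Cc3ccccc3)c1cc(OCc3ccccc3)c2c(c1Br)O[C@H](c4ccc(OCc5ccccc5)c(OCc5ccccc5)c4)[C@H](O)C2 | intermediate
4 | 3,4-bis(benzyloxy)benzaldehyde | O=Cc1ccc(OCc2ccccc2)c(OCc2ccccc2)c1 | starting material
5 | ethyl (Z)-3-[3,4-bis(benzyloxy)phenyl]prop-2-enoate | CCOC(=O)/C=C\c1ccc(OCc2ccccc2)c(OCc2ccccc2)c1 | intermediate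
6 | ethyl (2S,3S)-3-[3,4-bis(benzyloxy)phenyl]oxirane-2-carboxylate | O1[C@@H](c2ccc(OCc3ccccc3)c(OCc3ccccc3)c2)[C@H]1C(=O)OCC | intermediate
7 | 3,5-bis(benzyloxy)phenol | Oc1cc(OCc2ccccc2)cc(OCc2ccccc2)c1 | starting material
8 | 2-bromo-3,5-bis(benzyloxy)phenol | Oc1cc(OCc2ccccc2)cc(OCc2ccccc2)c1Br | intermediate
9 | ethyl (2S,3R)-3-[2-bromo-3,5-bis(benzyloxy)phenoxy]-3-[3,4-bis(benzyloxy)phenyl]-2-hydroxypropanoate | Brc1c(OCc2ccccc2)cc(OCc2ccccc2)cc1O[C@H](c3ccc(OCc4ccccc4)c(OCc4ccccc4)c3)[C@H](O)C(=O)OCC | intermediate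
10 | (2S,3R)-3-[2-bromo-3,5-bis(benzyloxy)phenoxy]-3-[3,4-bis(benzyloxy)phenyl]-2-hydroxypropanal | Brc1c(OCc2ccccc2)cc(OCc2ccccc2)cc1O[C@H](c3ccc(OCc4ccccc4)c(OCc4ccccc4)c3)[C@H](O)C=O | intermediate
11 | bromomagnesium 3,5-bis(benzyloxy)phenoxide | Br[Mg]Oc1cc(OCc2ccccc2)cc(OCc2ccccc2)c1 | intermediate
12 | 2-[(2R,3R)-3-[2-bromo-3,5-bis(benzyloxy)phenoxy]-3-[3,4-bis(benzyloxy)phenyl]-1,2-dihydroxypropyl]-3,5-bis(benzyloxy)phenol (C1 epimers) | Brc1c(OCc2ccccc2)cc(OCc2ccccc2)cc1O[C@H](c3ccc(OCc4ccccc4)c(OCc4ccccc4)c3)[C@H](O)C(O)c5c(O)cc(OCc6ccccc6)cc5OCc6ccccc6 | intermediate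
13 | seco-dimer ester: 12 with its phenol oxygen bonded to C3 of an ethyl (2S,3R)-3-[3,4-bis(benzyloxy)phenyl]-2-hydroxypropanoate chain | Brc1c(OCc2ccccc2)cc(OCc2ccccc2)cc1O[C@H](c3ccc(OCc4ccccc4)c(OCc4ccccc4)c3)[C@H](O)C(O)c5c(O[C@H](c7ccc(OCc8ccccc8)c(OCc8ccccc8)c7)[C@H](O)C(=O)OCC)cc(OCc6ccccc6)cc5OCc6ccccc6 | intermediate
14 | seco-dimer aldehyde: 13 with the ester reduced to the (2S,3R)-2-hydroxypropanal | Brc1c(OCc2ccccc2)cc(OCc2ccccc2)cc1O[C@H](c3ccc(OCc4ccccc4)c(OCc4ccccc4)c3)[C@H](O)C(O)c5c(O[C@H](c7ccc(OCc8ccccc8)c(OCc8ccccc8)c7)[C@H](O)C=O)cc(OCc6ccccc6)cc5OCc6ccccc6 | intermediate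
15 | 8-bromo-5,7,3',4'-tetra-O-benzylepicatechin-(4β→8)-5,7,3',4'-tetra-O-benzyl-2,3-cis-flavan-3,4-diol (C4 epimers of the lower unit) | O(Cc3ccccc3)c1cc(OCc3ccccc3)c2c(c1Br)O[C@H](c4ccc(OCc5ccccc5)c(OCc5ccccc5)c4)[C@H](O)[C@H]2c1c(OCc3ccccc3)cc(OCc3ccccc3)c2c1O[C@H](c4ccc(OCc5ccccc5)c(OCc5ccccc5)c4)[C@H](O)C2O | intermediate
16 | 8-bromo-5,7,3',4'-tetra-O-benzylepicatechin-(4β→8)-5,7,3',4'-tetra-O-benzylepicatechin-(4β→6)-8-bromo-5,7,3',4'-tetra-O-benzylepicatechin | O(Cc3ccccc3)c1cc(OCc3ccccc3)c2c(c1Br)O[C@H](c4ccc(OCc5ccccc5)c(OCc5ccccc5)c4)[C@H](O)[C@H]2c1c(OCc3ccccc3)cc(OCc3ccccc3)c2c1O[C@H](c4ccc(OCc5ccccc5)c(OCc5ccccc5)c4)[C@H](O)[C@H]2c1c(OCc3ccccc3)c(Br)c2c(c1OCc3ccccc3)C[C@@H](O)[C@@H](c4ccc(OCc5ccccc5)c(OCc5ccccc5)c4)O2 | intermediate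
17 | epicatechin-(4β→8)-epicatechin-(4β→6)-epicatechin, CNP0178679.3 | Oc1cc(O)c2c(c1)O[C@H](c1ccc(O)c(O)c1)[C@H](O)[C@H]2c1c(O)cc(O)c2c1O[C@H](c1ccc(O)c(O)c1)[C@H](O)[C@H]2c1c(O)cc2c(c1O)C[C@@H](O)[C@@H](c1ccc(O)c(O)c1)O2 | target

**Summary**

Total step count: 12.
Longest linear sequence: 9 steps (steps 3, 4, 6, 7, 8, 9, 10, 11, 12; 4 → 5 → 6 → 9 → 10 → 12 → 13 → 14 → 16 → 17).

The three steps most likely to fail, each with a fallback:

Step 6 (phenoxide opening of the glycidic ester; risks are attack at C2 and elimination of the β-aryloxy ester). The fallback swaps the ester electrophile for the alcohol and changes the oxidation-state order. It sets out from 6, which is reduced with NaBH4 in EtOH at 0 °C to [(2R,3S)-3-[3,4-bis(benzyloxy)phenyl]oxiran-2-yl]methanol F1. F1 is opened at the benzylic carbon by the sodium salt of 8 in aqueous NaOH/dioxane at 70 °C (the well-established opening of 3-aryl glycidols by phenoxides) to give (2R,3R)-3-[2-bromo-3,5-bis(benzyloxy)phenoxy]-3-[3,4-bis(benzyloxy)phenyl]propane-1,2-diol F2. Selective oxidation of the primary alcohol of F2 (TEMPO, PhI(OAc)2, CH2Cl2) then comes back to the route at aldehyde 10, bypassing 9.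

Step 8 (ortho-hydroxyalkylation with a sensitive α-hydroxy-β-aryloxy aldehyde). The fallback replaces the phenoxide-directed C–C bond formation by an aryllithium addition. It sets out from 8, which is O-allylated (allyl bromide, K2CO3, acetone) to 1-(allyloxy)-2-bromo-3,5-bis(benzyloxy)benzene F3. Bromine–lithium exchange on F3 (n-BuLi, THF, −78 °C) and addition of the aryllithium (2.2 equiv) to aldehyde 10 gives the O-allyl ether of 12, carbinol F4. Removal of the allyl group from F4 with Pd(PPh3)4 (zerovalent palladium) and morpholine returns to the route at 12.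

Step 11 (the double ring closure with capture by the hindered C6 nucleophile). The fallback separates ring formation from the interflavan coupling. It sets out from 14, which is treated with Yb(OTf)3 in CH2Cl2 containing 2-ethoxyethanol (10 equiv) and no 3; both pyran rings still close in one operation and the C4 cation is trapped by the alcohol to give the bench-stable 4β-(2-ethoxyethoxy) bis-flavan F5. F5 is then coupled with 3 (4 equiv) under TMSOTf in CH2Cl2 at −78 °C, the established activation for 4-alkoxy flavans, to come back to the route at 16.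

Further compounds
F1 | step 6 | [(2R,3S)-3-[3,4-bis(benzyloxy)phenyl]oxiran-2-yl]methanol | O1[C@@H](c2ccc(OCc3ccccc3)c(OCc3ccccc3)c2)[C@H]1CO
F2 | step 6 | (2R,3R)-3-[2-bromo-3,5-bis(benzyloxy)phenoxy]-3-[3,4-bis(benzyloxy)phenyl]propane-1,2-diol | Brc1c(OCc2ccccc2)cc(OCc2ccccc2)cc1O[C@H](c3ccc(OCc4ccccc4)c(OCc4ccccc4)c3)[C@H](O)CO
F3 | step 8 | 1-(allyloxy)-2-bromo-3,5-bis(benzyloxy)benzene | C=CCOc1cc(OCc2ccccc2)cc(OCc2ccccc2)c1Br
F4 | step 8 | O-allyl ether of 12, (2R,3R)-1-[2-(allyloxy)-4,6-bis(benzyloxy)phenyl]-3-[2-bromo-3,5-bis(benzyloxy)phenoxy]-3-[3,4-bis(benzyloxy)phenyl]propane-1,2-diol (C1 epimers) | Brc1c(OCc2ccccc2)cc(OCc2ccccc2)cc1O[C@H](c3ccc(OCc4ccccc4)c(OCc4ccccc4)c3)[C@H](O)C(O)c5c(OCC=C)cc(OCc6ccccc6)cc5OCc6ccccc6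
F5 | step 11 | 8-bromo-5,7,3',4'-tetra-O-benzylepicatechin-(4β→8)-4β-(2-ethoxyethoxy)-5,7,3',4'-tetra-O-benzylepicatechin | O(Cc3ccccc3)c1cc(OCc3ccccc3)c2c(c1Br)O[C@H](c4ccc(OCc5ccccc5)c(OCc5ccccc5)c4)[C@H](O)[C@H]2c1c(OCc3ccccc3)cc(OCc3ccccc3)c2c1O[C@H](c4ccc(OCc5ccccc5)c(OCc5ccccc5)c4)[C@H](O)[C@H]2OCCOCC
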